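**Route overview**

- Cuts: the side-chain CO2H and the C4 enol oxygen are tied back into a six-membered enol lactone; the C1–CH2 bond of the prenyl group is cut by a retro-[3,3] shift to an aryl 1,1-dimethylallyl ether on the C2 oxygen; then the aryl–CH2 bond of the lavandulyl chain, the benzylic C–phenyl bond, the O–C2 bond of the chromanone and the aryl–acyl bond are cut, back to 5,7-dihydroxycoumarin.
- Enabling feature: in the carbocycle (C1 quaternary, C2 ketone, C3 carrying the 3-phenylpropanoic acid, C4 enol OH, C5–C6 shared with the dimethylchromanone ring) the C2 oxygen is ortho to C1 and the acid reaches the C4 oxygen. The ring is therefore a masked phloroglucinol: as an arene it carries the prenyl unit on the C2 oxygen, and the lactone ring places its phenyl-bearing carbon peri to that oxygen, where it can distinguish the two faces at C1.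
- Forward order: the coumarin bicycle is bought; C8 acylation and oxa-Michael closure build the chromanone ring; conjugate arylation converts the pyranone ring into the 4-phenyl-dihydrocoumarin lactone; iodination and Negishi coupling attach the lavandulyl chain; O-alkylation and semihydrogenation put the 1,1-dimethylallyl group on oxygen; the Claisen shift moves it to C1 with dearomatisation; hydrolysis opens the lactone ring last.
- Stereochemistry: the cis-(2R,3S) chromanone pair comes from the quinine-catalysed oxa-Michael closure; the benzylic (S) centre from Rh(acac)(C2H4)2/(S)-SEGPHOS; the side-chain centre from (R)-lavandulol, carried through untouched; the quaternary C1 from the Claisen shift on the face opposite the pseudo-axial phenyl of the lactone.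

Key step: step 12

Assumption: (R)-lavandulol is taken as purchasable as the single natural enantiomer, and the target, drawn as one enol tautomer of a β-triketone, is expected to be isolated as its equilibrium tautomer mixture.

Step 1
Reactants: 1 5,7-dihydroxycoumarin; 2 tigloyl chloride
Product: 3 5,7-dihydroxy-8-tigloylcoumarin
Conditions: AlCl3 (3 equiv), PhNO2/ClCH2CH2Cl, 0 to 60 °C; aq. HCl work-up
Reagents that add atoms: none
Why: Friedel–Crafts acylation of the phloroglucinol-type ring, expected at C8 (between the 7-OH and the ring oxygen) as in the 4-alkyl- and 4-aryl-5,7-dihydroxycoumarin series, with the minor C6 isomer removed by crystallisation.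

Step 2
Reactants: 3 5,7-dihydroxy-8-tigloylcoumarin
Product: 4 5-(tert-butyldimethylsilyloxy)-7-hydroxy-8-tigloylcoumarin
Conditions: TBSCl (1.05 equiv), imidazole, CH2Cl2, 0 °C, short reaction time
Reagents that add atoms: tert-butyldimethylsilyl chloride, CC(C)(C)[Si](C)(C)Cl
Why: Selective silylation of the non-chelated phenol, since the 7-OH is held in a hydrogen bond to the tigloyl carbonyl; this removes the acidic 5-OH that would otherwise pair with the alkaloid catalyst at the wrong oxygen in step 3 and sit peri to the arylation site in step 4.

Step 3
Reactants: 4 5-(tert-butyldimethylsilyloxy)-7-hydroxy-8-tigloylcoumarin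
Product: 5 (8R,9S)-5-(tert-butyldimethylsilyloxy)-8,9-dimethyl-8,9-dihydropyrano[2,3-f]chromene-2,10-dione (coumarin with a cis-2,3-dimethylchroman-4-one ring on O7/C8)
Conditions: (−)-quinine (0.2 equiv), PhCl, 20 °C
Reagents that add atoms: none
Why: Cinchona-alkaloid-catalysed intramolecular oxa-Michael addition of the 7-OH to the tigloyl enone (6-endo closure), known for 7-hydroxy-8-tigloylcoumarins, in which the quinine–phenoxide ion pair selects the enone face to set the O-bearing carbon as R and kinetic protonation of the enol gives the cis methyl neighbour (S).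

Step 4
Reactants: 5 cis-chromanone coumarin silyl ether; 6 phenylboronic acid
Product: 7 (4S,8R,9S)-5-(tert-butyldimethylsilyloxy)-8,9-dimethyl-4-phenyl-3,4,8,9-tetrahydropyrano[2,3-f]chromene-2,10-dione
Conditions: Rh(acac)(C2H4)2 (3 mol%), (S)-SEGPHOS (3.3 mol%), 6 (5 equiv), dioxane/H2O 10:1, 60 °C
Reagents that add atoms: none
Why: Rhodium-catalysed asymmetric 1,4-addition of an arylboronic acid to a coumarin (Hayashi–Miyaura reaction), run without base so the cis-chromanone is not epimerised; the bisphosphine on rhodium selects the face of C4, and (S)-SEGPHOS is chosen because the (R)-ligand is known to give (R)-4-arylchroman-2-ones, which share the priority order found here.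

Step 5
Reactants: 7 4-phenyl-dihydrocoumarin chromanone silyl ether
Product: 8 (4S,8R,9S)-5-(tert-butyldimethylsilyloxy)-6-iodo-8,9-dimethyl-4-phenyl-3,4,8,9-tetrahydropyrano[2,3-f]chromene-2,10-dione
Conditions: NIS (1.2 equiv), CF3CO2H (0.3 equiv), MeCN, 0 °C to rt
Reagents that add atoms: N-iodosuccinimide, O=C1CCC(=O)N1I
Why: Electrophilic aromatic iodination at the only remaining C–H of the trioxygenated ring, which lies ortho to the silyloxy and alkoxy groups and para to the lactone oxygen, while the isolated phenyl ring is far less reactive.

Step 6
Reactants: 9 (R)-lavandulol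
Product: 10 (R)-lavandulyl iodide [(2R)-1-iodo-5-methyl-2-(prop-1-en-2-yl)hex-4-ene]
Conditions: PPh3, I2, imidazole, CH2Cl2, 0 °C to rt
Reagents that add atoms: iodine, II
Why: Appel iodination of the primary alcohol, which does not involve the neighbouring stereocentre or the two alkenes.

Step 7
Reactants: 10 (R)-lavandulyl iodide
Product: 11 (R)-lavandulylzinc iodide (LiCl complex, kept and titrated as a THF solution)
Conditions: Zn dust (activated with BrCH2CH2Br and Me3SiCl), LiCl, THF, 30 °C
Reagents that add atoms: zinc, [Zn]
Why: LiCl-promoted direct insertion of zinc into a primary C–I bond, a standard preparation of alkylzinc iodides that tolerates alkenes and does not touch the β-stereocentre.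

Step 8
Reactants: 8 aryl iodide silyl ether; 11 (R)-lavandulylzinc iodide
Product: 12 (4S,8R,9S)-5-(tert-butyldimethylsilyloxy)-8,9-dimethyl-6-[(2S)-5-methyl-2-(prop-1-en-2-yl)hex-4-enyl]-4-phenyl-3,4,8,9-tetrahydropyrano[2,3-f]chromene-2,10-dione
Conditions: Pd(OAc)2 (5 mol%), SPhos (10 mol%), 11 (1.8 equiv), THF, 25 to 45 °C
Reagents that add atoms: none
Why: Negishi sp2–sp3 coupling, in which the bulky electron-rich biarylphosphine lets the doubly ortho-substituted aryl–palladium–alkyl intermediate undergo reductive elimination faster than β-hydride elimination; the alkylzinc iodide is too weak a nucleophile and base to attack the lactone or ketone or to epimerise the cis-chromanone, and the side-chain centre changes descriptor from R to S only through the priority rules.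

Step 9
Reactants: 12 6-lavandulyl silyl ether
Product: 13 (4S,8R,9S)-5-hydroxy-8,9-dimethyl-6-[(2S)-5-methyl-2-(prop-1-en-2-yl)hex-4-enyl]-4-phenyl-3,4,8,9-tetrahydropyrano[2,3-f]chromene-2,10-dione
Conditions: Bu4NF (1.2 equiv), AcOH (1.5 equiv), THF, 0 °C
Reagents that add atoms: none
Why: Fluoride cleavage of an aryl silyl ether, buffered with acetic acid so that neither the lactone nor the cis-chromanone meets free base, and free of the acid that would cyclise the ortho-lavandulyl phenol.

Step 10
Reactants: 13 6-lavandulyl-5-hydroxy compound; 14 2-methylbut-3-yn-2-ol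
Product: 16 5-O-(2-methylbut-3-yn-2-yl) ether of 13, via 2-methylbut-3-yn-2-yl trifluoroacetate 15 (not isolated)
Conditions: 14, (CF3CO)2O, DBU, MeCN, −5 °C; then 13, DBU (1.05 equiv), CuCl2·2H2O (1 mol%), MeCN, −5 to 0 °C; pH 7 buffer quench
Reagents that add atoms: none
Why: Copper-catalysed propargylic etherification of a phenol, in which the phenoxide captures the copper-bound tertiary propargylic cation at the carbinol carbon (the standard route to aryl 1,1-dimethylpropargyl ethers); the trifluoroacetate leaving group is chosen so that every equivalent of DBU ends as a non-basic salt and the cis-chromanone never meets free amidine.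

Step 11
Reactants: 16 aryl 1,1-dimethylpropargyl ether
Product: 17 5-O-(2-methylbut-3-en-2-yl) ether of 13 (aryl 1,1-dimethylallyl ether)
Conditions: H2 (1 atm), Pd/CaCO3 poisoned with Pb(OAc)2 (Lindlar catalyst), quinoline, EtOAc, 20 °C, stopped after 1 equiv H2
Reagents that add atoms: none
Why: Lindlar semihydrogenation reduces the terminal alkyne to the vinyl group and leaves the trisubstituted and 1,1-disubstituted alkenes of the lavandulyl chain untouched.

Step 12
Reactants: 17 aryl 1,1-dimethylallyl ether
Product: 18 (4S,6S,8R,9S)-8,9-dimethyl-6-(3-methylbut-2-enyl)-6-[(2S)-5-methyl-2-(prop-1-en-2-yl)hex-4-enyl]-4-phenyl-3,4,8,9-tetrahydropyrano[2,3-f]chromene-2,5,10(6H)-trione (dearomatised enol lactone)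
Conditions: degassed PhMe (0.02 M), 80–100 °C
Reagents that add atoms: none
Why: Heating should trigger a concerted, suprafacial [3,3] sigmatropic shift through a chair-like transition state in which the aryl O–C(CH3)2 bond breaks while the vinyl CH2 terminus bonds to the lavandulyl-bearing ortho carbon, so the allyl unit arrives transposed as a finished prenyl group and the arene becomes a cyclohexa-2,4-dienone. The closest known reaction is the dearomative ortho-Claisen rearrangement of allyl and 1,1-dimethylallyl aryl ethers onto an already substituted ortho carbon (1-substituted 2-naphthyl ethers, phloroglucinol ethers, the dienone-forming first stage of the caged-xanthone cascade); no ring is closed, so no closure mode arises. The one new stereocentre, the quaternary carbon, is controlled by the (S)-benzylic carbon of the lactone: peri strain with the ether oxygen keeps the phenyl pseudo-axial, the doubly ortho-flanked ether must hold its O–C bond perpendicular to the arene and does so on the face away from that phenyl, and the suprafacial shift delivers the CH2 terminus on this same face, which puts prenyl anti to phenyl as the target requires. Site selectivity between the two ortho carbons is needed and is secured because the alternative, the ring-fusion carbon, would become a quaternary centre wedged against the phenyl-bearing methine inside the lactone ring, whereas the chosen carbon carries only a CH2 group. The dienone should be a thermodynamic sink because the trioxygenated ring has little aromatic stabilisation to lose and the product is a push-pull system (vinylogous ester through the chromanone oxygen, vinylogous anhydride through the lactone) that also sheds the strain of the crowded tertiary ether. The facial preference rests on conformational analysis and has not been measured on a fused dihydrocoumarin, so the epimer at the quaternary carbon is the by-product to look for.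

Step 13
Reactants: 18 dearomatised enol lactone
Product: 19 CNP0150579.2, (3S)-3-[(2R,3S,8S)-5-hydroxy-2,3-dimethyl-8-(3-methylbut-2-enyl)-8-[(2S)-5-methyl-2-(prop-1-en-2-yl)hex-4-enyl]-4,7-dioxo-3,4,7,8-tetrahydro-2H-chromen-6-yl]-3-phenylpropanoic acid
Conditions: NaHCO3 (2.2 equiv), THF/H2O 3:1, 0 °C to rt; then 1 M HCl to pH 3 at 0 °C
Reagents that add atoms: water, O
Why: Hydrolysis of an enol ester of a β-diketone (a vinylogous anhydride), whose leaving group is a stabilised triketone enolate, so bicarbonate should suffice; the resulting dianion is protected against enolisation at the chromanone, and acidification returns the acid and the C4 enol without touching any stereocentre.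

**Compound list**

1 | 5,7-dihydroxycoumarin | O=c1ccc2c(O)cc(O)cc2o1 | starting material
2 | tigloyl chloride, (E)-2-methylbut-2-enoyl chloride | C/C=C(\C)C(=O)Cl | starting material
3 | 5,7-dihydroxy-8-tigloylcoumarin | C/C=C(\C)C(=O)c1c(O)cc(O)c2ccc(=O)oc12 | intermediate
4 | 5-(tert-butyldimethylsilyloxy)-7-hydroxy-8-tigloylcoumarin | C/C=C(\C)C(=O)c1c(O)cc(O[Si](C)(C)C(C)(C)C)c2ccc(=O)oc12 | intermediate
5 | (8R,9S)-5-(tert-butyldimethylsilyloxy)-8,9-dimethyl-8,9-dihydropyrano[2,3-f]chromene-2,10-dione | CC(C)(C)[Si](C)(C)Oc1cc2O[C@H](C)[C@H](C)C(=O)c2c2oc(=O)ccc12 | intermediate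
6 | phenylboronic acid | OB(O)c1ccccc1 | starting material
7 | (4S,8R,9S)-5-(tert-butyldimethylsilyloxy)-8,9-dimethyl-4-phenyl-3,4,8,9-tetrahydropyrano[2,3-f]chromene-2,10-dione | CC(C)(C)[Si](C)(C)Oc1cc2O[C@H](C)[C@H](C)C(=O)c2c2OC(=O)C[C@@H](c3ccccc3)c12 | intermediate
8 | 6-iodo derivative of 7 | CC(C)(C)[Si](C)(C)Oc1c(I)c2O[C@H](C)[C@H](C)C(=O)c2c2OC(=O)C[C@@H](c3ccccc3)c12 | intermediate
9 | (R)-lavandulol, (2R)-5-methyl-2-(prop-1-en-2-yl)hex-4-en-1-ol | C=C(C)[C@@H](CC=C(C)C)CO | starting material
10 | (R)-lavandulyl iodide | C=C(C)[C@@H](CC=C(C)C)CI | intermediate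
11 | (R)-lavandulylzinc iodide (THF solution, LiCl complex) | C=C(C)[C@@H](CC=C(C)C)C[Zn]I | intermediate
12 | 6-lavandulyl 5-O-silyl ether, (4S,8R,9S) with (2S) side chain | CC(C)(C)[Si](C)(C)Oc1c(C[C@H](CC=C(C)C)C(C)=C)c2O[C@H](C)[C@H](C)C(=O)c2c2OC(=O)C[C@@H](c3ccccc3)c12 | intermediate
13 | 6-lavandulyl-5-hydroxy-4-phenyl-dihydrocoumarin chromanone | Oc1c(C[C@H](CC=C(C)C)C(C)=C)c2O[C@H](C)[C@H](C)C(=O)c2c2OC(=O)C[C@@H](c3ccccc3)c12 | intermediate
14 | 2-methylbut-3-yn-2-ol | C#CC(C)(C)O | starting material
15 | 2-methylbut-3-yn-2-yl trifluoroacetate | C#CC(C)(C)OC(=O)C(F)(F)F | intermediate (not isolated)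
16 | 5-O-(2-methylbut-3-yn-2-yl) ether of 13 | C#CC(C)(C)Oc1c(C[C@H](CC=C(C)C)C(C)=C)c2O[C@H](C)[C@H](C)C(=O)c2c2OC(=O)C[C@@H](c3ccccc3)c12 | intermediate
17 | 5-O-(2-methylbut-3-en-2-yl) ether of 13 | C=CC(C)(C)Oc1c(C[C@H](CC=C(C)C)C(C)=C)c2O[C@H](C)[C@H](C)C(=O)c2c2OC(=O)C[C@@H](c3ccccc3)c12 | intermediate
18 | dearomatised enol lactone with the prenyl/lavandulyl quaternary carbon, (4S,6S,8R,9S) | C=C(C)[C@@H](CC=C(C)C)C[C@]1(CC=C(C)C)C(=O)C3=C(OC(=O)C[C@H]3c4ccccc4)C2=C1O[C@H](C)[C@H](C)C2=O | intermediate
19 | CNP0150579.2 | C=C(C)[C@@H](CC=C(C)C)C[C@]1(CC=C(C)C)C(=O)C([C@@H](CC(=O)O)c2ccccc2)=C(O)C2=C1O[C@H](C)[C@H](C)C2=O | target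

Total step count: 13. Longest linear sequence: 11 steps (1 to 19 through steps 1–5 and 8–13); the lavandulyl branch adds steps 6 and 7.

**Steps most likely to fail**

Step 12. The rearrangement may proceed in part through the rotamer with the ether syn to the phenyl group, giving poor facial discrimination at the quaternary carbon, or the crowded tertiary ether may ionise and lose or scramble its allyl unit. The fallback puts the prenyl group on carbon directly under catalyst control. It sets out from phenol 13 and uses a base-free Tsuji–Trost dearomative C-allylation with tert-butyl 3-methylbut-2-en-1-yl carbonate F1 (made from 3-methylbut-2-en-1-ol and di-tert-butyl dicarbonate with catalytic DMAP), Pd2(dba)3 and either enantiomer of the DACH-phenyl Trost ligand in toluene at 0–25 °C. O-Allylation is reversible under these conditions, whereas attack of the lavandulyl-bearing ring carbon on the unsubstituted terminus of the prenyl–palladium complex is not; the ligand enantiomer that gives the required face would be kept. The fallback rejoins the route at 18.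

Step 10. The doubly ortho-flanked phenoxide may capture the tertiary propargylic electrophile too slowly, so that elimination of the trifluoroacetate or C-alkylation takes over, and prolonged contact with DBU may epimerise the methyl-bearing carbon next to the chromanone carbonyl. The fallback avoids both the amidine and the hydrogenation. It sets out from phenol 13 and uses a Tsuji–Trost O-allylation with tert-butyl 2-methylbut-3-en-2-yl carbonate F2 (made from 2-methylbut-3-en-2-ol and di-tert-butyl dicarbonate with catalytic DMAP) and Pd(PPh3)4 in THF at 0 °C, stopped early. Under these kinetic conditions the phenoxide should attack the more substituted terminus of the allyl–palladium complex and give the branched ether. The fallback rejoins the route at 17.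

Step 4. Insertion of the electron-rich, peri-substituted coumarin into the aryl–rhodium bond may be so slow that protodeboronation of the boronic acid outruns addition, or the silyl ether may be lost in the hot aqueous medium. The fallback separates C–C bond formation from the setting of the stereocentre. It sets out from 5 and 6: an oxidative Heck arylation (Pd(OAc)2, 1,10-phenanthroline, O2, DMF, 80 °C) should give (8R,9S)-5-(tert-butyldimethylsilyloxy)-8,9-dimethyl-4-phenyl-8,9-dihydropyrano[2,3-f]chromene-2,10-dione F3. Asymmetric conjugate reduction of this 4-phenylcoumarin would follow, with CuH generated from Cu(OAc)2·H2O, the enantiomer of DTBM-SEGPHOS that delivers the (S)-centre, (EtO)2MeSiH (1.1 equiv) and t-BuOH in toluene at 0 °C. The doubly ortho-substituted, vinylogous-ester ketone is expected to react much more slowly than the enoate. The fallback rejoins the route at 7.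

Further compounds
F1 | step 12 | tert-butyl 3-methylbut-2-en-1-yl carbonate | CC(C)=CCOC(=O)OC(C)(C)C
F2 | step 10 | tert-butyl 2-methylbut-3-en-2-yl carbonate | C=CC(C)(C)OC(=O)OC(C)(C)C
F3 | step 4 | (8R,9S)-5-(tert-butyldimethylsilyloxy)-8,9-dimethyl-4-phenyl-8,9-dihydropyrano[2,3-f]chromene-2,10-dione | CC(C)(C)[Si](C)(C)Oc1cc2O[C@H](C)[C@H](C)C(=O)c2c2oc(=O)cc(-c3ccccc3)c12
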